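In its first 6.0 min the larch run makes 16.1 mM of product against 13.3 mM in the alder run, which is more but not by much, although larch holds 3.00 times the substrate. The oak run, with less partner than alder, makes 9.2 mM in that time, which is less. So both reagents matter, and I want to know which of them holds the cedar run back.

in all of them: free catalyst 2.00 mM
- alder: substrate 100 mM; partner 250 mM
- birch: substrate 60.0 mM; partner 210 mM
- larch: substrate 300 mM; partner 250 mM
- oak: substrate 100 mM; partner 120 mM
- cedar: substrate 100 mM; partner 72.0 mM; time 42 min

| run | time / min | [product] / mM |
|---|---|---|
| alder run | 6.0 | 13.3 |
| alder run | 12 | 26.4 |
| alder run | 18 | 38.3 |
| alder run | 24 | 49.8 |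
| alder run | 30 | 59.4 |
| alder run | 36 | 68.4 |
| alder run | 42 | 77.2 |
| birch run | 6.0 | 11.0 |
| birch run | 12 | 20.8 |
| birch run | 18 | 29.6 |
| birch run | 24 | 37.5 |
| birch run | 30 | 44.4 |
| birch run | 36 | 49.5 |
| birch run | 42 | 53.7 |
| larch run | 6.0 | 16.1 |
| larch run | 12 | 31.4 |
| larch run | 18 | 46.5 |
| larch run | 24 | 60.2 |
| larch run | 30 | 74.0 |
| larch run | 36 | 86.9 |
| larch run | 42 | 99.5 |
| oak run | 6.0 | 9.2 |
| oak run | 12 | 18.0 |
| oak run | 18 | 26.1 |
| oak run | 24 | 34.2 |
| oak run | 30 | 41.6 |
| oak run | 36 | 48.4 |
| oak run | 42 | 54.6 |

(scatter of a reading: 0.3 mM)

- Overall: substrate + partner -> product, with free catalyst as catalyst.
- Constant volume, constant temperature.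
- The analysis sees a species whether free or bound.
- An order is taken over about fifteen percent of the charge, up and down.

* the exponent of [partner] in the starting rate at the charge of the alder run (at the point where two percent of the substrate have become product)
* the exponent of [substrate] in the starting rate at the charge of the alder run (at the point where two percent of the substrate have become product) (one fixed amount of product, the same in the runs compared)
* the birch run starts with 40.0 mM less of substrate and of partner than the alder run, and with no product. Compared where both hold the same amount of substrate, once fifteen percent of what the birch run was charged with has turned into product, is the birch run faster, slower or alike (within a tenth)?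
* product in the cedar run at 42 min, as a share of the substrate charged

The first interval of the larch, alder and oak runs is 6.0 min in each, and I read the time that each run takes per unit of product there. My own reckoning takes this time as a sum of a fixed part, a part going as one over c(substrate) and a part going as one over c(partner). Larch against alder then puts the substrate part at 0.261 of the alder time, and oak against alder puts the partner part at 0.411 of it, both readings that carry the scatter.

At the alder charge this makes a ladder of rungs. The substrate rung is the shortest, the fixed part takes the remaining 0.328, and the partner rung is the longest.

The two concentration rungs are equal where c(partner)/c(substrate) stands at 3.94, a reading, and I call this the crossing ratio: above it substrate holds the longer rung, below it partner does. The alder charge has a ratio of 2.50, below the crossing. The cedar charge has 0.720, also below it. Partner is the limiting reagent in the cedar run, with 72.0 mM against 100 mM of substrate, and equal losses push the ratio down as that run proceeds. At the cedar charge the partner rung is 70.8% of my summed time, more than the other rungs together, so I expect it to be the longest rung at the start of the cedar run.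

The forecast gives 0.41 for partner, 0.21 for substrate and alike for the comparison of birch with alder. For the cedar run it gives 37.5%, between 35.5% and 39.5%. Of birch against alder it says: “The rates are alike, so there is no visible product inhibition or catalyst loss.”

The cedar run gives 38.5%, with orders of 0.47 in partner and 0.22 in substrate at the alder charge.

    free catalyst + substrate → catalyst-substrate complex (100.2 L mol⁻¹ min⁻¹)
    catalyst-substrate complex + partner → loaded catalyst (27.30 L mol⁻¹ min⁻¹)
    loaded catalyst → product + free catalyst (40.86 min⁻¹)
    free catalyst + impurity → spent catalyst
    2 partner ⇌ idle reagent dimer, settled at all times (6.140 L mol⁻¹)

Birch against alder comes out alike; a gap beyond a tenth there would have made the forecast's answer wrong. At 42 min the cedar run, reckoned as charge less product, has a ratio of 0.545, below the crossing ratio of 3.94. The birch run moves the other way: it starts at 3.50, reaches 3.94 near 9.02 mM of product, and at 18.1 min, with product at half of its charged substrate and above the crossing, stands at 6.00.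

The data were generated by integration for substances that don't exist.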